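**Plan**

- Numbering as in germacranolides: carbocycle C1–C10, lactone C12(=O)–O–C8 with exocyclic C11=C13, C14 on C10, C15 on C4, ester oxygen on C6.
- Retrosynthesis: the C6 ester and two silyl ethers come off first. The ten-membered ring is then cut at C6–C7: the C6 carbinol sits next to C7 of the α-methylene-γ-lactone ring, so O–C6–C7–C11=C13 is a homoallylic alcohol, the adduct of a (4Z)-C6 enal and a C13-metalated C7=C11 butenolide.
- Further cuts: C7=C11 (ring-closing metathesis of a C8 2-(bromomethyl)acrylate), C8–C9 (alkoxyallylboration of a C9 enal), C9–C10 (formylation of a vinyl iodide), C4=C5 (ring-closing metathesis to a dihydropyranone), C2–C3 (methallylboration of (Z)-3-iodobut-2-enal).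
- Forward: one linear chain; the dihydropyranone arises first as a template and is opened by reduction, then the butenolide, then the ten-membered carbocycle, and last the ester and desilylation.
- Stereochemistry: C2 and C8/C9 from two (−)-Ipc2B allylborations (reagent control); C7 and C6 in the macrocyclisation (C8 and a chair transition state); the side chain from (R)-2-methylbutanoic acid; the 1(10)Z olefin from hydroalumination–iodination of but-2-yn-1-ol and the 4Z olefin from the six-membered lactone.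

Key step: step 15

**Route**

Step 1
Reactants: 1 but-2-yn-1-ol
Product: 3 (Z)-3-iodobut-2-en-1-ol, via cyclic alkenylaluminate 2 (not isolated)
Conditions: NaAlH2(OCH2CH2OMe)2, THF, 0 °C → rt; then I2, −78 → 0 °C
Reagents that add atoms: iodine, II
Why: Hydroxyl-directed trans-hydroalumination of the propargylic alcohol places aluminium on C3 in a five-membered alkoxyaluminate, and iodinolysis with retention should give the Z-iodoalkene that later becomes the 1(10)Z olefin (hydroalumination–iodination of a propargylic alcohol).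

Step 2
Reactants: 3 (Z)-3-iodobut-2-en-1-ol
Product: 4 (Z)-3-iodobut-2-enal
Conditions: MnO2, CH2Cl2, rt, dark
Reagents that add atoms: none
Why: Neutral heterogeneous oxidation of the primary allylic alcohol with MnO2 should give the enal without Z/E isomerisation (allylic alcohol oxidation).

Step 3
Reactants: 4 (Z)-3-iodobut-2-enal
Product: 5 (4S,5Z)-6-iodo-2-methylhepta-1,5-dien-4-ol
Conditions: (−)-Ipc2BOMe, 2-methylallylmagnesium chloride, Et2O, 0 °C → rt; then 4, −78 °C; NaOH, H2O2
Reagents that add atoms: 2-methylallylmagnesium chloride, C=C(C)C[Mg]Cl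
Why: Brown methallylboration through a chair transition state, in which the (−)-Ipc2B group (from (+)-α-pinene) directs the methallyl group to the Si face of the enal and should set C2 as S.

Step 4
Reactants: 5 (4S,5Z)-6-iodo-2-methylhepta-1,5-dien-4-ol
Product: 6 (4S,5Z)-6-iodo-2-methylhepta-1,5-dien-4-yl prop-2-enoate
Conditions: acryloyl chloride, Et3N, CH2Cl2, −20 → 0 °C
Reagents that add atoms: acryloyl chloride, C=CC(=O)Cl
Why: Plain O-acylation of the secondary allylic alcohol supplies C5 and C6 and the second olefin for metathesis (esterification with an acid chloride).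

Step 5
Reactants: 6 (4S,5Z)-6-iodo-2-methylhepta-1,5-dien-4-yl prop-2-enoate
Product: 7 (6S)-6-[(1Z)-2-iodoprop-1-en-1-yl]-4-methyl-5,6-dihydro-2H-pyran-2-one
Conditions: second-generation Grubbs catalyst (5 mol %), CH2Cl2 (5 mM), reflux
Reagents that add atoms: none
Why: Ring-closing metathesis of the acrylate with the 1,1-disubstituted olefin should give the six-membered lactone, whose ring holds C3 and C6 cis across C4=C5 and so fixes the 4Z geometry, while the trisubstituted iodoalkene stays inert.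

Step 6
Reactants: 7 (6S)-6-[(1Z)-2-iodoprop-1-en-1-yl]-4-methyl-5,6-dihydro-2H-pyran-2-one
Product: 8 (2Z)-2-methyl-3-[(2S)-4-methyl-6-oxo-3,6-dihydro-2H-pyran-2-yl]prop-2-enal
Conditions: Pd(PPh3)4 (5 mol %), CO (1 atm), Bu3SnH (slow addition), THF, 50 °C
Reagents that add atoms: carbon monoxide, [C-]#[O+]
Why: Oxidative addition of zerovalent palladium to the C–I bond with retention, CO insertion and hydride transfer from tin should give the Z-enal carrying C9 (palladium-catalysed reductive carbonylation of an alkenyl iodide).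

Step 7
Reactants: 8 (2Z)-2-methyl-3-[(2S)-4-methyl-6-oxo-3,6-dihydro-2H-pyran-2-yl]prop-2-enal and 9 1-methoxy-4-(prop-2-en-1-yloxy)benzene
Product: 11 (6S)-6-[(1Z,3R,4R)-3-hydroxy-4-(4-methoxyphenoxy)-2-methylhexa-1,5-dien-1-yl]-4-methyl-5,6-dihydro-2H-pyran-2-one, via (Z)-γ-aryloxyallylborane 10 (not isolated)
Conditions: 9, s-BuLi, THF, −78 °C; (−)-Ipc2BOMe; BF3·OEt2; then 8, −78 °C; aq. NaOAc, H2O2, 0 °C → rt
Reagents that add atoms: none
Why: Brown alkoxyallylboration, in which the (Z)-γ-aryloxyallylborane reacts through a chair transition state to give the syn C8/C9 diol monoether and the (−)-Ipc2B group directs attack to the Si face of the enal (9R, hence 8R), while the lactone is not touched at −78 °C.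

Step 8
Reactants: 11 (6S)-6-[(1Z,3R,4R)-3-hydroxy-4-(4-methoxyphenoxy)-2-methylhexa-1,5-dien-1-yl]-4-methyl-5,6-dihydro-2H-pyran-2-one
Product: 12 (2Z,5S,6Z,8R,9R)-9-(4-methoxyphenoxy)-3,7-dimethylundeca-2,6,10-triene-1,5,8-triol
Conditions: i-Bu2AlH (5 equiv), CH2Cl2, −78 → 0 °C; aq. potassium sodium tartrate
Reagents that add atoms: none
Why: Exhaustive 1,2-reduction of the unsaturated δ-lactone should open the template to the (Z)-allylic primary alcohol (C6) and free the C2 hydroxyl without touching the olefin geometry (hydride reduction of a lactone to a diol).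

Step 9
Reactants: 12 (2Z,5S,6Z,8R,9R)-9-(4-methoxyphenoxy)-3,7-dimethylundeca-2,6,10-triene-1,5,8-triol
Product: 13 (2Z,5S,6Z,8R,9R)-1,5,8-tris(tert-butyldimethylsilyloxy)-9-(4-methoxyphenoxy)-3,7-dimethylundeca-2,6,10-triene
Conditions: TBSOTf, 2,6-lutidine, CH2Cl2, −78 → 0 °C
Reagents that add atoms: tert-butyldimethylsilyl trifluoromethanesulfonate, CC(C)(C)[Si](C)(C)OS(=O)(=O)C(F)(F)F
Why: The silyl triflate should silylate all three hydroxyls, including the hindered C9 one, in one operation (silyl ether formation).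

Step 10
Reactants: 13 (2Z,5S,6Z,8R,9R)-1,5,8-tris(tert-butyldimethylsilyloxy)-9-(4-methoxyphenoxy)-3,7-dimethylundeca-2,6,10-triene
Product: 14 (3R,4R,5Z,7S,9Z)-4,7,11-tris(tert-butyldimethylsilyloxy)-5,9-dimethylundeca-1,5,9-trien-3-ol
Conditions: (NH4)2Ce(NO3)6, NaHCO3, MeCN–H2O (4:1), 0 °C
Reagents that add atoms: none
Why: Single-electron oxidation of the 4-methoxyphenyl ether to the quinone should release the C8 hydroxyl alone, the buffer and short contact time protecting the silyl ethers (oxidative aryl ether cleavage).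

Step 11
Reactants: 14 (3R,4R,5Z,7S,9Z)-4,7,11-tris(tert-butyldimethylsilyloxy)-5,9-dimethylundeca-1,5,9-trien-3-ol and 15 2-(bromomethyl)prop-2-enoic acid
Product: 16 (3R,4R,5Z,7S,9Z)-4,7,11-tris(tert-butyldimethylsilyloxy)-5,9-dimethylundeca-1,5,9-trien-3-yl 2-(bromomethyl)prop-2-enoate
Conditions: 15, N,N'-diisopropylcarbodiimide, DMAP (10 mol %), CH2Cl2, −20 → 0 °C
Reagents that add atoms: none
Why: Steglich esterification at low temperature with little DMAP should acylate the only free hydroxyl faster than the catalyst displaces the allylic bromide, and it brings in C11, C12 and C13.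

Step 12
Reactants: 16 (3R,4R,5Z,7S,9Z)-4,7,11-tris(tert-butyldimethylsilyloxy)-5,9-dimethylundeca-1,5,9-trien-3-yl 2-(bromomethyl)prop-2-enoate
Product: 17 (5R)-3-(bromomethyl)-5-[(1R,2Z,4S,6Z)-1,4,8-tris(tert-butyldimethylsilyloxy)-2,6-dimethylocta-2,6-dien-1-yl]furan-2(5H)-one
Conditions: second-generation Hoveyda–Grubbs catalyst (10 mol %), 1,4-benzoquinone (20 mol %), toluene (3 mM), 80 °C
Reagents that add atoms: none
Why: Ring-closing metathesis between the terminal vinyl group and the 1,1-disubstituted acrylate olefin should form the butenolide C7=C11 bond, a phosphine-free catalyst being chosen because the allylic bromide would alkylate a phosphine.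

Step 13
Reactants: 17 (5R)-3-(bromomethyl)-5-[(1R,2Z,4S,6Z)-1,4,8-tris(tert-butyldimethylsilyloxy)-2,6-dimethylocta-2,6-dien-1-yl]furan-2(5H)-one
Product: 18 (5R)-3-(bromomethyl)-5-[(1R,2Z,4S,6Z)-1,4-bis(tert-butyldimethylsilyloxy)-8-hydroxy-2,6-dimethylocta-2,6-dien-1-yl]furan-2(5H)-one
Conditions: camphor-10-sulfonic acid (0.2 equiv), MeOH–CH2Cl2 (1:1), 0 °C
Reagents that add atoms: none
Why: Acid-catalysed methanolysis should remove the unhindered primary silyl ether much faster than the two hindered secondary ones, and the amine-free acidic medium leaves the allylic bromide and the base-sensitive C8–H alone (selective desilylation).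

Step 14
Reactants: 18 (5R)-3-(bromomethyl)-5-[(1R,2Z,4S,6Z)-1,4-bis(tert-butyldimethylsilyloxy)-8-hydroxy-2,6-dimethylocta-2,6-dien-1-yl]furan-2(5H)-one
Product: 19 (2Z,5S,6Z,8R)-8-[(2R)-4-(bromomethyl)-5-oxo-2,5-dihydrofuran-2-yl]-5,8-bis(tert-butyldimethylsilyloxy)-3,7-dimethylocta-2,6-dienal
Conditions: Dess–Martin periodinane, NaHCO3, CH2Cl2, 0 °C; used at once
Reagents that add atoms: none
Why: Buffered Dess–Martin oxidation of the (Z)-allylic alcohol should give the (4Z)-enal without isomerisation and without touching the bromide.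

Step 15
Reactants: 19 (2Z,5S,6Z,8R)-8-[(2R)-4-(bromomethyl)-5-oxo-2,5-dihydrofuran-2-yl]-5,8-bis(tert-butyldimethylsilyloxy)-3,7-dimethylocta-2,6-dienal
Product: 21 (1(10)Z,2S,4Z,6R,7S,8R,9R)-2,9-bis(tert-butyldimethylsilyloxy)-6-hydroxygermacra-1(10),4,11(13)-trien-12,8-olide, via allylchromium dichloride 20 (not isolated)
Conditions: CrCl2 (10 equiv), THF (degassed), rt, 19 added by syringe pump over 10 h to 2 mM; aq. NH4Cl
Reagents that add atoms: none
Why: Two equivalents of CrCl2 reduce the allylic C13–Br bond to an allyl species of trivalent chromium (20), whose C7 terminus adds to the chromium-bound C6 aldehyde through a six-membered chair transition state (Cr–O–C6–C7–C11–C13) with allylic transposition, so that the C6–C7 bond, the ten-membered ring and the exocyclic C11=C13 methylene arise together. The closest known reaction type is the intramolecular Nozaki–Hiyama–Kishi allylation of ω-formyl 2-(bromomethyl)alk-2-enoates used to close the C6–C7 bond of ten-membered germacranolide rings, together with the chromium-mediated addition of 3-(bromomethyl)furan-2(5H)-ones to aldehydes. The ten-membered carbocycle closes by a 10-exo-trig addition to the aldehyde, SE2' at the allylmetal. C7 is controlled by the existing C8 centre, the aldehyde arm being delivered to the butenolide face opposite the C8–C9 bond, which should give the trans-fused lactone (7S); C6 is controlled by the chair transition state, in which the ring-fixed geometry of the allyl unit (C8 trans to C13 across C7=C11) and a pseudo-equatorial enal residue lead to the anti arrangement of the C6 oxygen and the C7–C8 bond (6R). The step needs γ- over α-attack, 1,2- over 1,4-addition, aldehyde over lactone attack, retention of the 4Z enal and ring closure over oligomerisation; these rest on the inherent SE2' and aldehyde selectivity of allylchromium reagents, the neutral medium and slow addition at high dilution.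

Step 16
Reactants: 21 (1(10)Z,2S,4Z,6R,7S,8R,9R)-2,9-bis(tert-butyldimethylsilyloxy)-6-hydroxygermacra-1(10),4,11(13)-trien-12,8-olide and 22 (R)-2-methylbutanoic acid
Product: 24 (1(10)Z,2S,4Z,6R,7S,8R,9R)-2,9-bis(tert-butyldimethylsilyloxy)-6-[(2R)-2-methylbutanoyloxy]germacra-1(10),4,11(13)-trien-12,8-olide, via mixed anhydride 23 (not isolated)
Conditions: 22, 2,4,6-trichlorobenzoyl chloride, Et3N, toluene, rt; then 21, DMAP, rt
Reagents that add atoms: none
Why: Yamaguchi esterification through the mixed anhydride should acylate the hindered C6 hydroxyl with retention at C6 and without epimerising the α-centre of the acid, before the C6 alkoxide can translactonise.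

Step 17
Reactants: 24 (1(10)Z,2S,4Z,6R,7S,8R,9R)-2,9-bis(tert-butyldimethylsilyloxy)-6-[(2R)-2-methylbutanoyloxy]germacra-1(10),4,11(13)-trien-12,8-olide
Product: 25 CNP0176600.1, (3aS,4R,5Z,8S,9Z,11R,11aR)-8,11-dihydroxy-6,10-dimethyl-3-methylidene-2-oxo-2,3,3a,4,7,8,11,11a-octahydrocyclodeca[b]furan-4-yl (2R)-2-methylbutanoate
Conditions: HF·pyridine, pyridine, THF, 0 °C → rt
Reagents that add atoms: none
Why: Buffered fluoride cleavage of the two secondary silyl ethers should free the C2 and C9 hydroxyls while the ester, the lactone and the α-methylene group survive (global desilylation).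

**Compound list**

1 | but-2-yn-1-ol | CC#CCO | starting material
2 | sodium cyclic alkenylaluminate (2,2-bis(2-methoxyethoxy)-3-methyl-2,5-dihydro-1,2-oxaaluminol-2-uide) | CC1=CCO[Al-]1(OCCOC)OCCOC.[Na+] | intermediate (not isolated)
3 | (Z)-3-iodobut-2-en-1-ol | C/C(I)=C/CO | intermediate
4 | (Z)-3-iodobut-2-enal | C/C(I)=C/C=O | intermediate
5 | (4S,5Z)-6-iodo-2-methylhepta-1,5-dien-4-ol | C=C(C)C[C@H](O)/C=C(/C)I | intermediate
6 | (4S,5Z)-6-iodo-2-methylhepta-1,5-dien-4-yl prop-2-enoate | C=C(C)C[C@H](OC(=O)C=C)/C=C(/C)I | intermediate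
7 | (6S)-6-[(1Z)-2-iodoprop-1-en-1-yl]-4-methyl-5,6-dihydro-2H-pyran-2-one | CC1=CC(=O)O[C@@H](C1)/C=C(/C)I | intermediate
8 | (2Z)-2-methyl-3-[(2S)-4-methyl-6-oxo-3,6-dihydro-2H-pyran-2-yl]prop-2-enal | CC1=CC(=O)O[C@@H](C1)/C=C(/C)C=O | intermediate
9 | 1-methoxy-4-(prop-2-en-1-yloxy)benzene (4-allyloxyanisole) | C=CCOc1ccc(OC)cc1 | starting material
10 | [(Z)-3-(4-methoxyphenoxy)prop-2-en-1-yl]diisopinocampheylborane | COc1ccc(O/C=C\CB([C@@H]2C[C@@H]3C[C@H]([C@H]2C)C3(C)C)[C@@H]2C[C@@H]3C[C@H]([C@H]2C)C3(C)C)cc1 | intermediate (not isolated)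
11 | (6S)-6-[(1Z,3R,4R)-3-hydroxy-4-(4-methoxyphenoxy)-2-methylhexa-1,5-dien-1-yl]-4-methyl-5,6-dihydro-2H-pyran-2-one | CC1=CC(=O)O[C@@H](C1)/C=C(/C)[C@@H](O)[C@H](Oc2ccc(OC)cc2)C=C | intermediate
12 | (2Z,5S,6Z,8R,9R)-9-(4-methoxyphenoxy)-3,7-dimethylundeca-2,6,10-triene-1,5,8-triol | OC/C=C(C)\C[C@H](O)/C=C(/C)[C@@H](O)[C@H](Oc1ccc(OC)cc1)C=C | intermediate
13 | (2Z,5S,6Z,8R,9R)-1,5,8-tris(tert-butyldimethylsilyloxy)-9-(4-methoxyphenoxy)-3,7-dimethylundeca-2,6,10-triene | CC(C)(C)[Si](C)(C)OC/C=C(C)\C[C@H](O[Si](C)(C)C(C)(C)C)/C=C(/C)[C@@H](O[Si](C)(C)C(C)(C)C)[C@H](Oc1ccc(OC)cc1)C=C | intermediate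
14 | (3R,4R,5Z,7S,9Z)-4,7,11-tris(tert-butyldimethylsilyloxy)-5,9-dimethylundeca-1,5,9-trien-3-ol | CC(C)(C)[Si](C)(C)OC/C=C(C)\C[C@H](O[Si](C)(C)C(C)(C)C)/C=C(/C)[C@@H](O[Si](C)(C)C(C)(C)C)[C@H](O)C=C | intermediate
15 | 2-(bromomethyl)prop-2-enoic acid | C=C(CBr)C(=O)O | starting material
16 | (3R,4R,5Z,7S,9Z)-4,7,11-tris(tert-butyldimethylsilyloxy)-5,9-dimethylundeca-1,5,9-trien-3-yl 2-(bromomethyl)prop-2-enoate | CC(C)(C)[Si](C)(C)OC/C=C(C)\C[C@H](O[Si](C)(C)C(C)(C)C)/C=C(/C)[C@@H](O[Si](C)(C)C(C)(C)C)[C@H](OC(=O)C(=C)CBr)C=C | intermediate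
17 | (5R)-3-(bromomethyl)-5-[(1R,2Z,4S,6Z)-1,4,8-tris(tert-butyldimethylsilyloxy)-2,6-dimethylocta-2,6-dien-1-yl]furan-2(5H)-one | CC(C)(C)[Si](C)(C)OC/C=C(C)\C[C@H](O[Si](C)(C)C(C)(C)C)/C=C(/C)[C@@H](O[Si](C)(C)C(C)(C)C)[C@@H]1OC(=O)C(CBr)=C1 | intermediate
18 | (5R)-3-(bromomethyl)-5-[(1R,2Z,4S,6Z)-1,4-bis(tert-butyldimethylsilyloxy)-8-hydroxy-2,6-dimethylocta-2,6-dien-1-yl]furan-2(5H)-one | OC/C=C(C)\C[C@H](O[Si](C)(C)C(C)(C)C)/C=C(/C)[C@@H](O[Si](C)(C)C(C)(C)C)[C@@H]1OC(=O)C(CBr)=C1 | intermediate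
19 | (2Z,5S,6Z,8R)-8-[(2R)-4-(bromomethyl)-5-oxo-2,5-dihydrofuran-2-yl]-5,8-bis(tert-butyldimethylsilyloxy)-3,7-dimethylocta-2,6-dienal | O=C/C=C(C)\C[C@H](O[Si](C)(C)C(C)(C)C)/C=C(/C)[C@@H](O[Si](C)(C)C(C)(C)C)[C@@H]1OC(=O)C(CBr)=C1 | intermediate
20 | allylchromium dichloride of 19 (C13–CrCl2 in place of C13–Br) | O=C/C=C(C)\C[C@H](O[Si](C)(C)C(C)(C)C)/C=C(/C)[C@@H](O[Si](C)(C)C(C)(C)C)[C@@H]1OC(=O)C(C[Cr](Cl)Cl)=C1 | intermediate (not isolated)
21 | (1(10)Z,2S,4Z,6R,7S,8R,9R)-2,9-bis(tert-butyldimethylsilyloxy)-6-hydroxygermacra-1(10),4,11(13)-trien-12,8-olide | C=C1C(=O)O[C@@H]2[C@@H]1[C@H](O)/C=C(/C)C[C@H](O[Si](C)(C)C(C)(C)C)/C=C(/C)[C@H]2O[Si](C)(C)C(C)(C)C | intermediate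
22 | (R)-2-methylbutanoic acid | CC[C@@H](C)C(=O)O | starting material
23 | (2R)-2-methylbutanoic 2,4,6-trichlorobenzoic anhydride | CC[C@@H](C)C(=O)OC(=O)c1c(Cl)cc(Cl)cc1Cl | intermediate (not isolated)
24 | (1(10)Z,2S,4Z,6R,7S,8R,9R)-2,9-bis(tert-butyldimethylsilyloxy)-6-[(2R)-2-methylbutanoyloxy]germacra-1(10),4,11(13)-trien-12,8-olide | C=C1C(=O)O[C@@H]2[C@@H]1[C@H](OC(=O)[C@H](C)CC)/C=C(/C)C[C@H](O[Si](C)(C)C(C)(C)C)/C=C(/C)[C@H]2O[Si](C)(C)C(C)(C)C | intermediate
25 | CNP0176600.1, (3aS,4R,5Z,8S,9Z,11R,11aR)-8,11-dihydroxy-6,10-dimethyl-3-methylidene-2-oxo-2,3,3a,4,7,8,11,11a-octahydrocyclodeca[b]furan-4-yl (2R)-2-methylbutanoate | C=C1C(=O)O[C@@H]2[C@@H]1[C@H](OC(=O)[C@H](C)CC)/C=C(/C)C[C@H](O)/C=C(/C)[C@H]2O | target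

**Count and risks**

Total step count: 17. Longest linear sequence: 17 steps (1 to 25).

Steps most likely to fail:

1. Step 15. The aldehyde may be attacked on the wrong face in the macrocyclic transition state, so that the C6 epimer forms, besides loss of material to intermolecular allylation. The fallback sets out from 19 and corrects C6 in the esterification instead of in the C–C bond formation: if the closure delivers mainly the C6-epimeric macrocyclic alcohol (6S)-6-epi-21 F1, a Mitsunobu reaction of F1 with acid 22 (PPh3, diisopropyl azodicarboxylate, toluene, 0 °C) inverts C6 and comes back to the route at 24.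

2. Step 12. The allylic bromide may alkylate the ruthenium carbene or its ligands, and bromide may already be lost by SN2' attack of the acylation catalyst in step 11. The fallback sets out from 14 and 15 and introduces the bromide only after metathesis. Acid 15 is treated with 4-methoxybenzyl alcohol and NaH (THF, 0 °C) to give 2-{[(4-methoxyphenyl)methoxy]methyl}prop-2-enoic acid F2. Alcohol 14 is esterified with F2 (N,N'-diisopropylcarbodiimide, DMAP) to the C8 ester F3. Ring-closing metathesis (second-generation Grubbs catalyst, toluene, 80 °C) gives the 3-[(4-methoxybenzyloxy)methyl]butenolide F4. DDQ (CH2Cl2–pH 7 buffer) frees the 3-(hydroxymethyl)butenolide F5, and CBr4/PPh3 (CH2Cl2, 0 °C) comes back to the route at 17.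

3. Step 6. Hydride may be transferred to the alkenylpalladium before CO insertion (hydrodeiodination), or palladium hydride may isomerise the Z-enal. The fallback sets out from 7 and brings in C9 at the alcohol level: Stille coupling with (tributylstannyl)methanol (Pd(PPh3)4, toluene, 80 °C) gives the (Z)-allylic alcohol (6S)-6-[(1Z)-3-hydroxy-2-methylprop-1-en-1-yl]-4-methyl-5,6-dihydro-2H-pyran-2-one F6, and MnO2 (CH2Cl2, rt) comes back to the route at 8.

**Further compounds**

F1 | step 15 | (1(10)Z,2S,4Z,6S,7S,8R,9R)-2,9-bis(tert-butyldimethylsilyloxy)-6-hydroxygermacra-1(10),4,11(13)-trien-12,8-olide | C=C1C(=O)O[C@@H]2[C@@H]1[C@@H](O)/C=C(/C)C[C@H](O[Si](C)(C)C(C)(C)C)/C=C(/C)[C@H]2O[Si](C)(C)C(C)(C)C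
F2 | step 12 | 2-{[(4-methoxyphenyl)methoxy]methyl}prop-2-enoic acid | C=C(COCc1ccc(OC)cc1)C(=O)O
F3 | step 12 | (3R,4R,5Z,7S,9Z)-4,7,11-tris(tert-butyldimethylsilyloxy)-5,9-dimethylundeca-1,5,9-trien-3-yl 2-{[(4-methoxyphenyl)methoxy]methyl}prop-2-enoate | CC(C)(C)[Si](C)(C)OC/C=C(C)\C[C@H](O[Si](C)(C)C(C)(C)C)/C=C(/C)[C@@H](O[Si](C)(C)C(C)(C)C)[C@H](OC(=O)C(=C)COCc1ccc(OC)cc1)C=C
F4 | step 12 | (5R)-3-{[(4-methoxyphenyl)methoxy]methyl}-5-[(1R,2Z,4S,6Z)-1,4,8-tris(tert-butyldimethylsilyloxy)-2,6-dimethylocta-2,6-dien-1-yl]furan-2(5H)-one | CC(C)(C)[Si](C)(C)OC/C=C(C)\C[C@H](O[Si](C)(C)C(C)(C)C)/C=C(/C)[C@@H](O[Si](C)(C)C(C)(C)C)[C@@H]1OC(=O)C(COCc2ccc(OC)cc2)=C1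
F5 | step 12 | (5R)-3-(hydroxymethyl)-5-[(1R,2Z,4S,6Z)-1,4,8-tris(tert-butyldimethylsilyloxy)-2,6-dimethylocta-2,6-dien-1-yl]furan-2(5H)-one | CC(C)(C)[Si](C)(C)OC/C=C(C)\C[C@H](O[Si](C)(C)C(C)(C)C)/C=C(/C)[C@@H](O[Si](C)(C)C(C)(C)C)[C@@H]1OC(=O)C(CO)=C1
F6 | step 6 | (6S)-6-[(1Z)-3-hydroxy-2-methylprop-1-en-1-yl]-4-methyl-5,6-dihydro-2H-pyran-2-one | CC1=CC(=O)O[C@@H](C1)/C=C(/C)CO
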